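The numbers in the tables are simulated with made-up constants, and the scatter is random.

- Each percent of substrate charged stands as substrate, as target, or as something these readings do not show.

| setting | south-east | north | Monday's | Tuesday's | Wednesday's | Thursday's |
|---|---|---|---|---|---|---|
| substrate | 0.25 M | 0.38 M | 0.50 M | 0.50 M | 0.50 M | 0.50 M |
| gas | 39 mM (held) | 39 mM (held) | 39 mM (held) | 39 mM (held) | 39 mM (held) | 39 mM (held) |
| temperature | 75 °C | 110 °C | 110 °C |  | 80 °C | 140 °C |
| remark | run made earlier | run made earlier |  | at 140 °C until 15 min, from then on at 80 °C |  |  |
| time |  |  | 80 min | 80 min | 80 min | 80 min |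

| run | time / min | target / % | substrate / % |
|---|---|---|---|
| south-east | 25.0 | 22.9 | 46.3 |
| south-east | 60.0 | 24.7 | 24.0 |
| south-east | 120 | 16.7 | 12.3 |
| south-east | 180 | 10.0 | 7.6 |
| south-east | 300 | 4.4 | 2.9 |
| north | 10.0 | 3.7 | 53.7 |
| north | 20.0 | 2.8 | 30.7 |
| north | 30.0 | 1.2 | 17.4 |
| north | 40.0 | 1.2 | 9.3 |
| north | 50.0 | 0.7 | 5.5 |

(readings scatter by 0.3 percentage points)

- at the start none of the gas is in solution

- the best flask by amount of target, in percent of the substrate charged; "all alike" if 1.5 percentage points covers them all (Monday's / Tuesday's / Wednesday's / Thursday's / all alike)
- amount of target at the end, in percent of the substrate charged, Monday's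
- amount of target at the end, in percent of the substrate charged, Tuesday's
- amount of target at the end, in percent of the substrate charged, Wednesday's
- amount of target at the end, in percent of the substrate charged, Thursday's

- The two runs seem to contradict each other: the south-east run holds 22.9% target at 25.0 min with about half of its substrate left, while the north run holds 3.7% at 10.0 min with about half left.
- Like conversion thus goes with unlike target. South-east target reads 24.7% at 60.0 min and then falls together with substrate, so the two look like an exchanging pair.
- The last north target readings lie close to their scatter of 0.3 percentage points, so all the north readings are pooled: target over substrate is 0.0823, the standing ratio, target held per substrate once the two fall together.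
- The last three south-east readings give 1.36, so the ratio reads lower in the hotter north run. The two runs also differ in charge, but taking temperature as the cause clears the contradiction, and the reckoning below rests on that assumption.
- In the north run target is a small correction to substrate, so the substrate line gives the fall, 0.0570 min⁻¹. Carried to the larger charge of Monday's, which is an assumption, it leaves 0.996% substrate at 80 min, and so 0.0820% target.
- Taking the logarithm of the ratio as straight in temperature gives 0.913 at 80 °C and 0.00742 at 140 °C. This reckoning therefore favours Wednesday's, while Tuesday's ends at the same temperature on whatever substrate its hot start left.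
- The forecast names Wednesday's, with 0.1%, 2%, 15% and 0.01% for Monday's through Thursday's, holding that “Target formation is therefore exothermic and reversible”.
- The flasks give 0.0771%, 4.58%, 14.3% and 0% in that order, and the best is Wednesday's.

    substrate + partner ⇌ target (K = 14.8 M⁻¹, k = 0.585 M⁻¹ min⁻¹, Ea = 52.0 kJ mol⁻¹, ΔH = −76.0 kJ mol⁻¹)
    substrate + 2 partner → side product (k = 14.7 M⁻² min⁻¹, Ea = 40.0 kJ mol⁻¹)
    partner → decomposed reagent (k = 0.0237 min⁻¹, Ea = 120 kJ mol⁻¹)
    gas ⇌ partner, rate k4*(csat - [partner]) (kL = 30.1 min⁻¹)
    (constants at 80 °C)

- Monday's ends at a ratio of 0.0784 against 0.0823, and Wednesday's and Tuesday's end at 0.814 and 0.797 against 0.913, despite Tuesday's hot start. Partner, unseen in the readings, stands in Wednesday's at 0.0388 M after 40.0 min and 0.0389 M after 80.0 min, against a saturation of 39 mM, so over that stretch substrate meets a nearly constant partner: pseudo-first-order. The reverse step is the main reason for Thursday's result: without it, Thursday's ends at 72.3% target, not 0%.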